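**Retrosynthetic overview**
1. The target comes from its bis(benzyl ether) by hydrogenolysis in the last step.
2. The tetrahydropyran comes from an acyclic (S)-δ-hydroxy aryl enone in one flask: a boron-tethered oxa-Michael addition closes a 1,3,2-dioxaborinane and sets the C4 oxygen syn to C6; a reductive oxa-cyclisation of the aryl ketone then closes the tetrahydropyran and sets C2 cis to C6.
3. The δ-hydroxy enone comes from cross-metathesis of an (S)-homoallylic alcohol with an aryl vinyl ketone.
4. The homoallylic alcohol comes from eugenol (benzylation, hydroboration, iridium-catalysed allylation, which sets the only reagent-controlled stereocentre); the vinyl ketone comes from O-benzylvanillin.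
5. Ring order: dioxaborinane (temporary, lost on work-up), then tetrahydropyran, in the same operation; both arene rings are bought.

Assumption: the SMILES is read as the (2S,4S,6S) isomer, with the 2- and 6-substituents cis (both equatorial) and the 4-OH axial, trans to both.

**Step 1**
Reactants: 1 eugenol (4-allyl-2-methoxyphenol)
Product: 2 benzyl eugenol [4-allyl-1-(benzyloxy)-2-methoxybenzene]
Conditions: BnBr, K2CO3, acetone, reflux
Reagents that add atoms: benzyl bromide, BrCc1ccccc1
Why: Williamson ether synthesis, the phenoxide displacing bromide from benzyl bromide; no stereocentre is formed.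

**Step 2**
Reactants: 2 benzyl eugenol
Product: 4 primary alcohol 3-[4-(benzyloxy)-3-methoxyphenyl]propan-1-ol, via B-alkyl-9-BBN adduct 3 (not isolated)
Conditions: 9-BBN, THF, 0 °C to rt; then NaOH, H2O2, 0 °C
Reagents that add atoms: hydrogen peroxide, OO
Why: Hydroboration–oxidation, 9-BBN placing boron on the terminal carbon of the allyl group (anti-Markovnikov) and peroxide oxidation converting C–B to C–OH; no stereocentre is formed.

**Step 3**
Reactants: 4 primary alcohol 3-[4-(benzyloxy)-3-methoxyphenyl]propan-1-ol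
Product: 6 (3S)-1-[4-(benzyloxy)-3-methoxyphenyl]hex-5-en-3-ol, via aldehyde 5 (not isolated)
Conditions: allyl acetate (2 equiv), [Ir(cod)Cl]2 (2.5 mol %), (R)-Cl,MeO-BIPHEP (5 mol %), 4-chloro-3-nitrobenzoic acid (10 mol %), Cs2CO3 (20 mol %), THF, 100 °C
Reagents that add atoms: allyl acetate, CC(=O)OCC=C
Why: Krische transfer-hydrogenative carbonyl allylation, in which the alcohol is dehydrogenated to aldehyde 5 and allylated by the chiral cyclometallated allyliridium complex through a closed chair transition state; the (R)-ligand is expected to give the 3S carbinol (the facial sense that gives (R)-1-arylbut-3-en-1-ols, with allyl outranking the 2-arylethyl group here), to be confirmed by Mosher analysis.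

**Step 4**
Reactants: 7 O-benzylvanillin [4-(benzyloxy)-3-methoxybenzaldehyde]
Product: 8 rac-1-[4-(benzyloxy)-3-methoxyphenyl]prop-2-en-1-ol
Conditions: vinylmagnesium bromide, THF, −78 to 0 °C; aq. NH4Cl
Reagents that add atoms: vinylmagnesium bromide, C=C[Mg]Br
Why: Grignard 1,2-addition to the aldehyde; the carbinol centre is racemic and is removed by oxidation in the next step.

**Step 5**
Reactants: 8 rac-1-[4-(benzyloxy)-3-methoxyphenyl]prop-2-en-1-ol
Product: 9 aryl vinyl ketone 1-[4-(benzyloxy)-3-methoxyphenyl]prop-2-en-1-one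
Conditions: MnO2 (10 equiv), CH2Cl2, rt; used at once
Reagents that add atoms: none
Why: MnO2 oxidation of an allylic, benzylic alcohol to the enone; the benzyl ether and the arene are untouched.

**Step 6**
Reactants: 6 (3S)-1-[4-(benzyloxy)-3-methoxyphenyl]hex-5-en-3-ol; 9 aryl vinyl ketone
Product: 10 (2E,5S)-1,7-bis[4-(benzyloxy)-3-methoxyphenyl]-5-hydroxyhept-2-en-1-one
Conditions: 9 (2 equiv), second-generation Hoveyda–Grubbs catalyst [RuCl2(H2IMes)(=CH-C6H4-2-OiPr)] (5 mol %), CH2Cl2, 40 °C
Reagents that add atoms: none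
Why: Olefin cross-metathesis between an electron-rich terminal alkene and an electron-poor enone, which favours the cross product as the E isomer; the C5 stereocentre is not involved, and the δ-hydroxyl cannot add to its own enone (it would form a four-membered ring).

**Step 7 (key step)**
Reactants: 10 (2E,5S)-1,7-bis[4-(benzyloxy)-3-methoxyphenyl]-5-hydroxyhept-2-en-1-one
Product: 13 (2S,4S,6S)-2-[4-(benzyloxy)-3-methoxyphenyl]-6-{2-[4-(benzyloxy)-3-methoxyphenyl]ethyl}tetrahydro-2H-pyran-4-ol, via cyclic phenylboronate 11 (not isolated), via O-boryl tetrahydropyran 12 (not isolated)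
Conditions: PhB(OH)2 (1.2 equiv), quinine-derived amine–thiourea (10 mol %), 4 Å MS, CH2Cl2, rt; then Et3SiH (4 equiv), TMSOTf (0.5 equiv), −78 to −40 °C; aq. NaHCO3
Reagents that add atoms: phenylboronic acid, OB(O)c1ccccc1
Why: Proposed new method: the 5-OH forms a boronic hemiester whose B–OH adds to the enone through a chair-like six-membered transition state with both substituents equatorial, closing the cis-4,6-disubstituted dioxaborinane 11 and setting the new carbinol centre syn to C5 (Falck-type boronic acid oxa-Michael addition of δ-hydroxy enones); TMSOTf then activates the aryl ketone, the boron-bound O5 closes the tetrahydropyran as a cyclic oxocarbenium ion, and Et3SiH attacks axially on the half-chair that has the side chain pseudo-equatorial and the boryloxy group pseudo-axial, giving the 2,6-cis ring with the C4 oxygen axial (closest known reaction: Kishi/Olah-type reductive etherification of δ-oxygenated aryl ketones; using the boronate oxygen directly as the nucleophile is the untested part).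

**Step 8**
Reactants: 13 (2S,4S,6S)-2-[4-(benzyloxy)-3-methoxyphenyl]-6-{2-[4-(benzyloxy)-3-methoxyphenyl]ethyl}tetrahydro-2H-pyran-4-ol
Product: 14 (2S,4S,6S)-2-(4-hydroxy-3-methoxyphenyl)-6-[2-(4-hydroxy-3-methoxyphenyl)ethyl]tetrahydro-2H-pyran-4-ol
Conditions: H2 (1 atm), 10% Pd/C, EtOAc–MeOH, rt, stopped at full conversion
Reagents that add atoms: none
Why: Catalytic hydrogenolysis of the two aryl benzyl ethers, which under neutral conditions cleave much faster than the cyclic secondary benzylic C–O bond; no stereocentre is touched.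

**Compound list**
1 | eugenol (4-allyl-2-methoxyphenol) | COc1cc(CC=C)ccc1O | starting material
2 | 4-allyl-1-(benzyloxy)-2-methoxybenzene | COc1cc(CC=C)ccc1OCc1ccccc1 | intermediate
3 | 9-{3-[4-(benzyloxy)-3-methoxyphenyl]propyl}-9-borabicyclo[3.3.1]nonane | COc1cc(CCCB2C3CCCC2CCC3)ccc1OCc1ccccc1 | intermediate (not isolated)
4 | 3-[4-(benzyloxy)-3-methoxyphenyl]propan-1-ol | COc1cc(CCCO)ccc1OCc1ccccc1 | intermediate
5 | 3-[4-(benzyloxy)-3-methoxyphenyl]propanal | COc1cc(CCC=O)ccc1OCc1ccccc1 | intermediate (not isolated)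
6 | (3S)-1-[4-(benzyloxy)-3-methoxyphenyl]hex-5-en-3-ol | COc1cc(CC[C@H](O)CC=C)ccc1OCc1ccccc1 | intermediate
7 | 4-(benzyloxy)-3-methoxybenzaldehyde (O-benzylvanillin) | COc1cc(C=O)ccc1OCc1ccccc1 | starting material
8 | rac-1-[4-(benzyloxy)-3-methoxyphenyl]prop-2-en-1-ol | COc1cc(C(O)C=C)ccc1OCc1ccccc1 | intermediate
9 | 1-[4-(benzyloxy)-3-methoxyphenyl]prop-2-en-1-one | COc1cc(C(=O)C=C)ccc1OCc1ccccc1 | intermediate
10 | (2E,5S)-1,7-bis[4-(benzyloxy)-3-methoxyphenyl]-5-hydroxyhept-2-en-1-one | COc1cc(CC[C@H](O)C/C=C/C(=O)c2ccc(OCc3ccccc3)c(OC)c2)ccc1OCc1ccccc1 | intermediate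
11 | 1-[4-(benzyloxy)-3-methoxyphenyl]-2-[(4S,6S)-6-{2-[4-(benzyloxy)-3-methoxyphenyl]ethyl}-2-phenyl-1,3,2-dioxaborinan-4-yl]ethan-1-one (cis ring) | COc1cc(CC[C@H]2C[C@@H](CC(=O)c3ccc(OCc4ccccc4)c(OC)c3)OB(c3ccccc3)O2)ccc1OCc1ccccc1 | intermediate (not isolated)
12 | (2S,4S,6S)-2-[4-(benzyloxy)-3-methoxyphenyl]-6-{2-[4-(benzyloxy)-3-methoxyphenyl]ethyl}tetrahydro-2H-pyran-4-yl triethylsilyl phenylboronate | COc1cc(CC[C@H]2C[C@H](OB(c3ccccc3)O[Si](CC)(CC)CC)C[C@@H](c3ccc(OCc4ccccc4)c(OC)c3)O2)ccc1OCc1ccccc1 | intermediate (not isolated)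
13 | (2S,4S,6S)-2-[4-(benzyloxy)-3-methoxyphenyl]-6-{2-[4-(benzyloxy)-3-methoxyphenyl]ethyl}tetrahydro-2H-pyran-4-ol | COc1cc(CC[C@H]2C[C@H](O)C[C@@H](c3ccc(OCc4ccccc4)c(OC)c3)O2)ccc1OCc1ccccc1 | intermediate
14 | (2S,4S,6S)-2-(4-hydroxy-3-methoxyphenyl)-6-[2-(4-hydroxy-3-methoxyphenyl)ethyl]tetrahydro-2H-pyran-4-ol | COc1cc(CC[C@H]2C[C@H](O)C[C@@H](c3ccc(O)c(OC)c3)O2)ccc1O | target

**Step count and risks**
Total step count: 8. Longest linear sequence: 6 (steps 1, 2, 3, 6, 7, 8).

Most at risk is step 7: the boronate oxygen may be too poor a nucleophile, the β-boryloxy ketone may eliminate, or the electron-rich benzylic ether may be over-reduced. The fallback sets out from 10 and rejoins the route at 13. The boronic acid oxa-Michael addition is run alone and boron is removed oxidatively (H2O2, Na2CO3) to give the syn-diol (3S,5S)-1,7-bis[4-(benzyloxy)-3-methoxyphenyl]-3,5-dihydroxyheptan-1-one F1. NaBH4 in MeOH at 0 °C reduces the ketone to (3S,5S)-1,7-bis[4-(benzyloxy)-3-methoxyphenyl]heptane-1,3,5-triol F2 as a mixture of C1 epimers. Catalytic camphorsulfonic acid in CH2Cl2 then ionises the p-alkoxybenzylic alcohol, and O5 closes the ring under thermodynamic control (2,6-cis, both substituents equatorial). No hydride is present in that ring closure, so over-reduction cannot occur, and the C4 centre is not involved.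

Second is step 6: ketone 9 can polymerise or dimerise before it metathesises. The fallback sets out from 6 and 8 and rejoins at 10. Alcohol 6 is cross-metathesised with the storable allylic alcohol 8 (same ruthenium catalyst) to give (2E,5S)-1,7-bis[4-(benzyloxy)-3-methoxyphenyl]hept-2-ene-1,5-diol F3 as a mixture of C1 epimers. MnO2 in CH2Cl2 then oxidises only the allylic, benzylic carbinol, leaving the aliphatic 5-OH, to give 10.

Third is step 3: the catalytic allylation may give low conversion or insufficient ee with this electron-rich substrate. The fallback sets out from 4 and rejoins at 6. Alcohol 4 is oxidised (TEMPO, PhI(OAc)2) to aldehyde 5, now isolated, and allylated under reagent control with (+)-B-allyldiisopinocampheylborane (Et2O, −78 °C; then NaOH, H2O2), which gives the 3S alcohol 6 for aldehydes where allyl outranks the other chain. This detour makes no compound outside the compound list (none, F0).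

**Further compounds**
F1 | step 7 | (3S,5S)-1,7-bis[4-(benzyloxy)-3-methoxyphenyl]-3,5-dihydroxyheptan-1-one | COc1cc(CC[C@H](O)C[C@H](O)CC(=O)c2ccc(OCc3ccccc3)c(OC)c2)ccc1OCc1ccccc1
F2 | step 7 | (3S,5S)-1,7-bis[4-(benzyloxy)-3-methoxyphenyl]heptane-1,3,5-triol (C1 epimers) | COc1cc(CC[C@H](O)C[C@H](O)CC(O)c2ccc(OCc3ccccc3)c(OC)c2)ccc1OCc1ccccc1
F3 | step 6 | (2E,5S)-1,7-bis[4-(benzyloxy)-3-methoxyphenyl]hept-2-ene-1,5-diol (C1 epimers) | COc1cc(CC[C@H](O)C/C=C/C(O)c2ccc(OCc3ccccc3)c(OC)c2)ccc1OCc1ccccc1
F0 | step 3 | none | none
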